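## Analysis of the target

Target 41 consists of two 4-(4-hydroxyphenyl)chroman-2-ones joined through C3–C3′. In chroman-2-one numbering the unprimed half is the 5,6,7,8-tetrahydroxy lactone, whose benzene (C4a to C8a) is ring A, and the primed half is the 5′,7′-dihydroxy lactone, whose benzene is ring B. The four contiguous stereocentres are 4R,3S,3′S,4′S. The C4 aryl group and C3′ are cis on the ring A lactone, whereas C3 and the C4′ aryl group are trans on the ring B lactone, so the halves are not related by symmetry and a dimerisation cannot serve. Both C3–H and C3′–H are α to an aryl ester and epimerise with base. Trans is the stable arrangement in such lactones, so ring B can be set by equilibration, but the cis ring A lactone must be closed late and kept away from base. C4 and C4′ are doubly benzylic, and the eight free phenols include a benzene with oxygen on five adjacent carbons that oxidises readily in air. The hard part is ring A, a hexasubstituted benzene with oxygen on C5, C6, C7, C8 and C8a and a tertiary stereocentre as the only carbon substituent, on C4a. The strategy rests on this pattern: C6, C7, C8 and C8a map onto the four ring carbons of a squarate-derived trialkoxycyclobutenone, and C4a and C5 onto an oxygen-substituted alkyne that already carries C4 and C3.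

## Retrosynthetic reasoning

**Ring A lactone and the phenols (41 from 39, 39 from 38).** The last bond made is O1–C2 of ring A. It is left to the end because the 3,4-cis lactone is the less stable epimer and C3–H stays only weakly acidic as long as C2 is a tert-butyl ester. A boron Lewis acid cleaves the six methyl ethers and the tert-butyl ester of 39 to the seco acid 40, which lactonises in the acidic work-up. Once ring A is fully deprotected, closure through the oxygen on C8a or on C5 gives the same compound 41. Before that, buffered fluoride removes the three aryl silyl groups of 38.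

**Ring B configuration (38 from 37).** The 3′,4′-trans lactone is the thermodynamic one, so 38 is traced to its C3′ epimer 37. In 37 the only acidic C–H is C3′–H, so base can correct C3′ without touching C3, C4 or C4′.

**Ring B (37 from 30 and 34).** Cutting C3′–C4′ and O1′–C2′ gives the acid 30 and the ortho-quinone methide 36, released in the flask from sulfone 34. This cut joins the phloroglucinol half convergently, and a chiral carbene catalyst decides the face of 36, hence C4′. Sulfone 34 comes from carbinol 33, made from aldehyde 31 and Grignard reagent 32; the aldehyde fixes the position of the new carbon on ring B.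

**Freeing the ring B handle (30 from 28).** The phenol on C8a of 28 is silylated so that it cannot attack the activated C2′ carboxyl, and the silyl ester on C2′ is hydrolysed.

**Ring A (28 from 20 and 23), the key disconnection.** The bonds C4a–C8a and C5–C6 are cut, which takes the benzene apart into cyclobutenone 23 (C6, C7, C8, C8a) and silyloxyalkyne 20 (C4a, C5, with C4, C3, C2 and C2′ attached). No other cut delivers five differentiated oxygens and the C4 side chain in one operation without relying on electrophilic substitution of a crowded arene. The forward reaction must join the ketene carbon to the alkyne carbon that bears C4 and must leave C3 and C4 untouched.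

**The C5–O bond (20 from 17).** The silyl ynol ether is made from the terminal alkyne by acetylide oxidation and O-silylation. This needs a strong base and a nucleophilic peroxide, which an ordinary diester would not survive: C3 would enolise and the ynolate would cyclise onto the C2′ ester through a five-membered ring. C2′ is therefore carried as the free acid 17. Its carboxylate is inert, and the same silylation converts it into a silyl ester that the ynol ether tolerates.

**Ester pattern (17 from 16, 16 from 15, 15 from 13).** C2 is made a tert-butyl ester so that it neither enolises easily nor lactonises with the phenol formed in the key step. The ethyl ester on C2′ is saponified together with removal of the alkynyl silyl group. The C2 acid 15 comes from imide 13 by peroxide cleavage of the auxiliary.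

**C3 (13 from 10 and 11).** The C3–C3′ bond is cut. Alkylation of the imide enolate of 10 with bromoacetate 11 sets C3 under control of the auxiliary, independently of C4. A one-step union of C3 and C4 by a Nicholas-type propargylation of an imide boron enolate was considered and rejected. That reaction type is syn-selective across the new bond, which after annulation corresponds to a 3,4-trans ring A, whereas the target needs the anti relationship that gives the cis lactone.

**C4 (10 from 7 and 8, 7 from 5, 5 from 3 and 4, 3 from 1 and 2).** The C4–alkyne bond is cut. Enantioselective conjugate addition of silylacetylene 4 to the arylidene Meldrum's acid 3 sets C4. Hydrolysis with decarboxylation of 5 gives acid 7, which is attached to auxiliary 8. Compound 3 is the Knoevenagel product of 1 and 2.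

**Cyclobutenone (23 from 22, 22 from 21).** Silylation of the hydroxycyclobutenone 22, obtained by monoreduction of dimethyl squarate 21.

## Alternatives that were turned down

**Alternative 1:** Ring A is cut at C3–C4 and O1–C2. The ring B lactone acetic acid A2 is activated and converted by a chiral triazolylidene catalyst into an enolate that adds to the tetramethoxy ortho-quinone methide A3 in a formal [4+2], giving the heptamethyl ether A1.
- For: it is the most convergent plan, the cis relationship in ring A is the natural outcome of this cycloaddition, and only demethylation remains. On step count and convergence it is stronger than the chosen route.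
- Against: A3 is a hexasubstituted quinone methide stabilised by four donors and flanked at the methide carbon by the carbonyl and a methoxy group, so it is a poor electrophile for a β-branched enolate. A2 carries an aryl lactone, the very group carbene catalysts acylate, and an acidic C3′–H, so ring opening and enolisation at the wrong carbon compete under the basic conditions. The catalyst must override the stereocentre next to the enolate carbon. The pentaoxygenated arene behind A3 still has to be made by stepwise arene chemistry.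
- Comparison: the chosen strategy is longer, but it places all six ring A substituents by the connectivity of two components and sets C3 and C4 in acyclic steps before the crowded arene exists. It uses the carbene annulation only for the easier, trioxygenated ring B partner, where a later base equilibration is allowed.

**Alternative 2:** The C3–C4 and C3′–C4′ bonds are formed together. Diene A4 and the fumarate ester imide A5 combine under a chiral copper bis(oxazoline) Lewis acid to the cyclohexene A6, whose alkene carbons are later cut apart.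
- For: one catalytic step sets all four stereocentres. The adduct has the aryl groups cis to each other and the two carbonyl groups trans, which translates into cis ring A and trans ring B. On stereochemical economy it is clearly stronger than the chosen route, which needs three separate stereodefining operations.
- Against: after cleavage of the alkene, C4 and C4′ each carry only a carbonyl stub. Both benzo rings, the pentaoxygenated ring A and the phloroglucinol ring B, must then be built from two α-aryl carbonyl groups that epimerise easily and have to be told apart. A 1,4-diaryl diene is also a sluggish diene.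
- Comparison: the stereocentres are the smaller problem of this target. The chosen strategy spends its key step on the hexasubstituted ring A and gets C3 and C4 from auxiliary and catalyst control of well-known reliability.

**Alternative 3:** Ring B is cut at C4′–C4a′. A boron Lewis acid in a fluorinated alcohol ionises the carbinol A7 (either epimer), and the ester arene attacks the cation to give the trans lactone A8.
- For: the closure is stereoconvergent at the carbinol carbon, gives the stable trans lactone directly, and needs no chiral catalyst. For ring B alone it is at least as good as the carbene annulation used here.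
- Against: it is an endgame for ring B only and presupposes a ring A half with C3 and C4 set and a pentaoxygenated aryl group in place. The configuration of the C3′/C4′ pair relative to C3 rests on substrate control in the preceding aldol step, and strong acid meets a doubly benzylic, electron-rich C4.
- Comparison: it does not address ring A, which the chosen strategy solves. Its ring closure is kept as the fallback for step 16.

Key step: step 12

Assumption: in steps 2 and 16 the ligand or precatalyst enantiomer written is taken to give the configuration drawn; if the sense of induction is the reverse, the antipode is used and nothing else changes.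

## Route

Step 1
Reactants: 1 4-methoxybenzaldehyde; 2 2,2-dimethyl-1,3-dioxane-4,6-dione (Meldrum's acid)
Product: 3 5-[(4-methoxyphenyl)methylidene]-2,2-dimethyl-1,3-dioxane-4,6-dione
Conditions: H2O, 75 °C
Reagents that add atoms: none
Why: Knoevenagel condensation of an aromatic aldehyde with the strongly acidic Meldrum's acid needs no catalyst in hot water, and the product should crystallise from the medium.

Step 2
Reactants: 3 arylidene Meldrum's acid; 4 ethynyltrimethylsilane
Product: 5 5-[(1R)-1-(4-methoxyphenyl)-3-(trimethylsilyl)prop-2-yn-1-yl]-2,2-dimethyl-1,3-dioxane-4,6-dione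
Conditions: Rh(acac)(C2H4)2 (5 mol %), (S)-3,5-Xyl-MeO-BIPHEP (6 mol %), 4 (excess), 1,4-dioxane, 60 °C
Reagents that add atoms: none
Why: Rhodium-catalysed enantioselective conjugate alkynylation of arylidene Meldrum's acids with silylacetylenes is an established reaction type; the alkynylrhodium bisphosphine complex adds to one face of the alkylidene and sets C4. The silyl group suppresses alkyne dimerisation.

Step 3
Reactants: 5 Meldrum's acid adduct
Product: 7 (3R)-3-(4-methoxyphenyl)-5-(trimethylsilyl)pent-4-ynoic acid, via malonic acid 6 (not isolated)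
Conditions: DMF/H2O (10:1), 100 °C
Reagents that add atoms: water, O
Why: Hydrolysis of the acylal followed by decarboxylation of the malonic acid is the standard unmasking of Meldrum's acid adducts; C4 is not α to a carbonyl group and cannot epimerise.

Step 4
Reactants: 7 alkynoic acid; 8 (4R)-4-benzyl-1,3-oxazolidin-2-one
Product: 10 (4R)-4-benzyl-3-[(3R)-3-(4-methoxyphenyl)-5-(trimethylsilyl)pent-4-ynoyl]-1,3-oxazolidin-2-one, via mixed anhydride 9 (not isolated)
Conditions: PivCl, Et3N, THF, −20 °C; then 8, LiCl, −20 °C → rt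
Reagents that add atoms: none
Why: N-Acylation of the oxazolidinone through the mixed pivalic anhydride with LiCl activation needs no strong base; the nucleophile attacks the less hindered carbonyl of 9.

Step 5
Reactants: 10 imide; 11 ethyl bromoacetate
Product: 13 ethyl (3R,4R)-3-{[(4R)-4-benzyl-2-oxo-1,3-oxazolidin-3-yl]carbonyl}-4-(4-methoxyphenyl)-6-(trimethylsilyl)hex-5-ynoate, via sodium enolate 12 (not isolated)
Conditions: NaHMDS, THF, −78 °C; then 11, −78 → −40 °C
Reagents that add atoms: none
Why: Evans alkylation: the chelated Z-enolate 12 is shielded on one face by the benzyl group of the (R)-auxiliary, so the bromoacetate enters from the other face and sets C3 anti to the C4 aryl group (chain C2–C3–C4–alkyne drawn zigzag), the relationship that becomes the 3,4-cis lactone. A one-step Nicholas propargylation of an imide enolate would be syn-selective and was therefore not used.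

Step 6
Reactants: 13 alkylated imide
Product: 15 (2R,3R)-2-(2-ethoxy-2-oxoethyl)-3-(4-methoxyphenyl)-5-(trimethylsilyl)pent-4-ynoic acid, via peroxy acid 14 (not isolated)
Conditions: LiOH, H2O2, THF/H2O, 0 °C; then aq. Na2SO3; aq. HCl to pH 3
Reagents that add atoms: hydrogen peroxide, OO
Why: Hydroperoxide attacks the exocyclic imide carbonyl much faster than the ethyl ester and does not enolise C3; sulfite reduces the peroxy acid 14, and auxiliary 8 is recovered.

Step 7
Reactants: 15 C2 acid
Product: 16 1-tert-butyl 4-ethyl (2R)-2-[(1R)-1-(4-methoxyphenyl)-3-(trimethylsilyl)prop-2-yn-1-yl]butanedioate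
Conditions: tert-butyl 2,2,2-trichloroacetimidate, BF3·OEt2 (cat.), cyclohexane/CH2Cl2, rt
Reagents that add atoms: tert-butyl 2,2,2-trichloroacetimidate, CC(C)(C)OC(=N)C(Cl)(Cl)Cl
Why: Acid-catalysed O-alkylation with the trichloroacetimidate esterifies hindered acids without base, so C3 is not at risk. The tert-butyl ester is chosen for C2 because it neither enolises easily nor lactonises with the phenol formed in step 12.

Step 8
Reactants: 16 diester
Product: 17 (3R,4S)-3-(tert-butoxycarbonyl)-4-(4-methoxyphenyl)hex-5-ynoic acid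
Conditions: LiOH, THF/MeOH/H2O, rt; then aq. HCl to pH 3
Reagents that add atoms: lithium hydroxide, [Li+].[OH-]
Why: Saponification distinguishes the unhindered ethyl ester from the hindered tert-butyl ester, and the same medium removes the alkynyl silyl group; hydroxide is too weak a base to enolise the tert-butyl ester at C3.

Step 9
Reactants: 17 alkyne acid
Product: 20 1-tert-butyl 4-(triisopropylsilyl) (2R)-2-[(1R)-1-(4-methoxyphenyl)-3-(triisopropylsilyloxy)prop-2-yn-1-yl]butanedioate, via dilithium acetylide 18 (not isolated), via dilithium ynolate 19 (not isolated)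
Conditions: LiHMDS (2.0 equiv), THF, −78 °C; LiOOtBu (from tBuOOH and LiHMDS), −78 → 0 °C; then TIPSOTf, −78 → 0 °C
Reagents that add atoms: tert-butyl hydroperoxide, CC(C)(C)OO; triisopropylsilyl trifluoromethanesulfonate, CC(C)[Si](C(C)C)(C(C)C)OS(=O)(=O)C(F)(F)F
Why: Oxidation of a lithium acetylide with lithium tert-butyl peroxide to the ynolate, followed by O-silylation with a bulky silyl triflate, is the standard route to silyloxyalkynes. The C2′ carboxylate is neither enolised by LiHMDS nor attacked by the peroxide or the ynolate, and the C2 ester could be reached by the ynolate carbon only through a four-membered ring. The silylation also turns the carboxylate into a silyl ester that is inert toward the ynol ether.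

Step 10
Reactants: 21 3,4-dimethoxycyclobut-3-ene-1,2-dione (dimethyl squarate)
Product: 22 4-hydroxy-2,3-dimethoxycyclobut-2-en-1-one (racemic)
Conditions: LiAlH(OtBu)3, THF, −78 °C
Reagents that add atoms: none
Why: 1,2-Reduction of one of the two equivalent carbonyl groups of a squarate ester by a hindered alkoxyaluminium hydride stops at the 4-hydroxycyclobutenone, as does the addition of organolithium reagents to squarates.

Step 11
Reactants: 22 hydroxycyclobutenone
Product: 23 4-(tert-butyldimethylsilyloxy)-2,3-dimethoxycyclobut-2-en-1-one (racemic)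
Conditions: TBSCl, imidazole, DMF, 0 °C
Reagents that add atoms: tert-butyldimethylsilyl chloride, CC(C)(C)[Si](C)(C)Cl
Why: Silylation of the secondary alcohol under mild, non-acidic conditions avoids the acid-induced loss of methanol that leads to a cyclobutenedione; the racemic centre becomes aromatic in step 12.

Step 12
Reactants: 20 silyloxyalkyne; 23 silyloxycyclobutenone
Product: 28 1-tert-butyl 4-(triisopropylsilyl) (2R)-2-[(R)-[3-(tert-butyldimethylsilyloxy)-2-hydroxy-4,5-dimethoxy-6-(triisopropylsilyloxy)phenyl](4-methoxyphenyl)methyl]butanedioate, via vinylketene 24 (not isolated), via vinylcyclobutenone 25 (not isolated), via dienylketene 26 (not isolated), via cyclohexadienone 27 (not isolated)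
Conditions: toluene, 110 °C (argon)
Reagents that add atoms: none
Why: This is a Danheiser benzannulation of a cyclobutenone with a silyloxyalkyne, combined with the easy thermal opening of 4-oxygenated, squarate-derived cyclobutenones. Conrotatory 4π opening of 23, with the silyloxy group turning outward, gives vinylketene 24. Its ketene carbon, the future C8a, is attacked by the alkyne carbon of 20 that bears C4 (C4a), and the [2+2] cycloaddition is completed by the C5–C6 bond to give 25. Compound 25 opens (4π) to dienylketene 26, which closes the benzene ring by a thermal disrotatory 6π electrocyclisation between C8 and C8a to 27, and 27 tautomerises to phenol 28. The ring is thus closed by electrocyclisation and not by substitution on an arene, so all six substituents are placed by the connectivity of the two components. No stereocentre is formed, and C3 and C4 are spectators under neutral, aprotic heating. The one selectivity needed is the orientation of the ketene–alkyne [2+2], which is secured by the polarisation of the ynol ether, nucleophilic at the carbon remote from oxygen. The new hydroxyl on C8a stays free because C2 is a tert-butyl ester and C2′ could only form a seven-membered lactone.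

Step 13
Reactants: 28 ring A phenol
Product: 30 (3R,4R)-4-[2,3-bis(tert-butyldimethylsilyloxy)-4,5-dimethoxy-6-(triisopropylsilyloxy)phenyl]-3-(tert-butoxycarbonyl)-4-(4-methoxyphenyl)butanoic acid, via silyl ester 29 (not isolated)
Conditions: TBSOTf, 2,6-lutidine, CH2Cl2, 0 °C; then AcOH/THF/H2O, 40 °C
Reagents that add atoms: tert-butyldimethylsilyl trifluoromethanesulfonate, CC(C)(C)[Si](C)(C)OS(=O)(=O)C(F)(F)F
Why: The silyl triflate silylates the hindered phenol without forming a phenoxide, so no silyl migration between the oxygens on C8 and C8a can occur. Aqueous acetic acid then cleaves only the silyl ester, since aryl silyl ethers and the tert-butyl ester are stable to it.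

Step 14
Reactants: 31 2-hydroxy-4,6-dimethoxybenzaldehyde; 32 4-methoxyphenylmagnesium bromide
Product: 33 2-[hydroxy(4-methoxyphenyl)methyl]-3,5-dimethoxyphenol (racemic)
Conditions: 32 (2.2 equiv), THF, 0 °C → rt; aq. NH4Cl
Reagents that add atoms: none
Why: Grignard addition to a salicylaldehyde, the first equivalent being consumed by the phenol. The commercial aldehyde fixes the position of the new carbon on ring B, which a direct hydroxyalkylation of the parent phenol would not guarantee.

Step 15
Reactants: 33 benzhydrol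
Product: 34 3,5-dimethoxy-2-[(4-methoxyphenyl)(4-methylbenzenesulfonyl)methyl]phenol (racemic)
Conditions: TsNa, HCO2H/H2O, rt
Reagents that add atoms: sodium 4-methylbenzenesulfinate, Cc1ccc(S(=O)[O-])cc1.[Na+]
Why: Acid ionises the electron-rich benzhydrol and the sulfinate traps the stabilised cation at sulfur (SN1 substitution). The resulting sulfone is the usual base-triggered source of ortho-quinone methides.

Step 16
Reactants: 30 acid; 34 sulfone
Product: 37 tert-butyl (2S,3R)-3-[2,3-bis(tert-butyldimethylsilyloxy)-4,5-dimethoxy-6-(triisopropylsilyloxy)phenyl]-2-[(3R,4S)-5,7-dimethoxy-4-(4-methoxyphenyl)-2-oxo-3,4-dihydro-2H-chromen-3-yl]-3-(4-methoxyphenyl)propanoate, via acyl imidazole 35 (not isolated), via ortho-quinone methide 36 (not isolated)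
Conditions: CDI, THF, rt; then 34, (5aR,10bS)-2-mesityl-5a,10b-dihydro-4H,6H-indeno[2,1-b][1,2,4]triazolo[4,3-d][1,4]oxazin-2-ium tetrafluoroborate (20 mol %), Cs2CO3, THF, rt
Reagents that add atoms: none
Why: The carbene-catalysed formal [4+2] of activated aliphatic acids with ortho-quinone methides released from 2-(sulfonylmethyl)phenols is a known route to cis-3,4-disubstituted dihydrocoumarins. The carbene turns 35 into a chiral azolium enolate that adds to the methide carbon of 36 (C3′–C4′), and the phenoxide then closes the lactone (O1′–C2′) and releases the catalyst. The catalyst selects the face of 36 and so sets C4′; C3 is α only to the tert-butyl ester and the oxygen on C8a is silylated, so neither interferes.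

Step 17
Reactants: 37 cis lactone
Product: 38 tert-butyl (2S,3R)-3-[2,3-bis(tert-butyldimethylsilyloxy)-4,5-dimethoxy-6-(triisopropylsilyloxy)phenyl]-2-[(3S,4S)-5,7-dimethoxy-4-(4-methoxyphenyl)-2-oxo-3,4-dihydro-2H-chromen-3-yl]-3-(4-methoxyphenyl)propanoate
Conditions: DBU, toluene, rt
Reagents that add atoms: none
Why: Base-mediated epimerisation at C3′, the only acidic C–H, equilibrates the cis lactone to the more stable trans lactone, in which the C4′ aryl group and the C3 substituent lie on opposite faces. C3, C4 and C4′ are untouched.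

Step 18
Reactants: 38 trans lactone
Product: 39 tert-butyl (2S,3R)-2-[(3S,4S)-5,7-dimethoxy-4-(4-methoxyphenyl)-2-oxo-3,4-dihydro-2H-chromen-3-yl]-3-(4-methoxyphenyl)-3-(2,3,6-trihydroxy-4,5-dimethoxyphenyl)propanoate
Conditions: TBAF, AcOH, THF, 0 °C → rt (argon)
Reagents that add atoms: none
Why: Buffered fluoride cleaves the three aryl silyl ethers without leaving free phenoxide, which protects the hydroquinone from air oxidation and the lactone from opening. The tert-butyl ester keeps ring A open.

Step 19
Reactants: 39 triol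
Product: 41 (3S,4R)-3-[(3S,4S)-5,7-dihydroxy-4-(4-hydroxyphenyl)-2-oxo-3,4-dihydro-2H-chromen-3-yl]-5,6,7,8-tetrahydroxy-4-(4-hydroxyphenyl)-3,4-dihydro-2H-chromen-2-one, via seco acid 40 (not isolated)
Conditions: BBr3, CH2Cl2, −78 °C → rt; then H2O, aq. HCl (argon)
Reagents that add atoms: none
Why: Boron tribromide cleaves the six aryl methyl ethers and the tert-butyl ester, and acid 40 lactonises in the acidic work-up; closure through the oxygen on C8a or on C5 gives the same compound. No base is present, so the cis relationship at C3/C4 from step 5 is kept. Boron complexation of the aryl ethers deactivates the arenes toward the tert-butyl cation, and air is excluded because of the pentaoxygenated ring.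

## Compound list

1 | 4-methoxybenzaldehyde | COc1ccc(C=O)cc1 | starting material
2 | 2,2-dimethyl-1,3-dioxane-4,6-dione (Meldrum's acid) | CC1(C)OC(=O)CC(=O)O1 | starting material
3 | 5-[(4-methoxyphenyl)methylidene]-2,2-dimethyl-1,3-dioxane-4,6-dione | COc1ccc(C=C2C(=O)OC(C)(C)OC2=O)cc1 | intermediate
4 | ethynyltrimethylsilane | C#C[Si](C)(C)C | starting material
5 | 5-[(1R)-1-(4-methoxyphenyl)-3-(trimethylsilyl)prop-2-yn-1-yl]-2,2-dimethyl-1,3-dioxane-4,6-dione | C[Si](C)(C)C#C[C@@H](c1ccc(OC)cc1)C1C(=O)OC(C)(C)OC1=O | intermediate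
6 | 2-[(1R)-1-(4-methoxyphenyl)-3-(trimethylsilyl)prop-2-yn-1-yl]propanedioic acid | C[Si](C)(C)C#C[C@@H](c1ccc(OC)cc1)C(C(=O)O)C(=O)O | intermediate
7 | (3R)-3-(4-methoxyphenyl)-5-(trimethylsilyl)pent-4-ynoic acid | C[Si](C)(C)C#C[C@@H](c1ccc(OC)cc1)CC(=O)O | intermediate
8 | (4R)-4-benzyl-1,3-oxazolidin-2-one | O=C1N[C@H](Cc2ccccc2)CO1 | starting material
9 | (3R)-3-(4-methoxyphenyl)-5-(trimethylsilyl)pent-4-ynoic 2,2-dimethylpropanoic anhydride | C[Si](C)(C)C#C[C@@H](c1ccc(OC)cc1)CC(=O)OC(=O)C(C)(C)C | intermediate
10 | (4R)-4-benzyl-3-[(3R)-3-(4-methoxyphenyl)-5-(trimethylsilyl)pent-4-ynoyl]-1,3-oxazolidin-2-one | C[Si](C)(C)C#C[C@@H](c1ccc(OC)cc1)CC(=O)N1[C@H](Cc2ccccc2)COC1=O | intermediate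
11 | ethyl bromoacetate | CCOC(=O)CBr | starting material
12 | sodium (Z)-enolate of 10 | C[Si](C)(C)C#C[C@@H](c1ccc(OC)cc1)/C=C(\[O-])N1[C@H](Cc2ccccc2)COC1=O.[Na+] | intermediate
13 | ethyl (3R,4R)-3-{[(4R)-4-benzyl-2-oxo-1,3-oxazolidin-3-yl]carbonyl}-4-(4-methoxyphenyl)-6-(trimethylsilyl)hex-5-ynoate | C[Si](C)(C)C#C[C@@H](c1ccc(OC)cc1)[C@H](C(=O)N1[C@H](Cc2ccccc2)COC1=O)CC(=O)OCC | intermediate
14 | (2R,3R)-2-(2-ethoxy-2-oxoethyl)-3-(4-methoxyphenyl)-5-(trimethylsilyl)pent-4-yneperoxoic acid | C[Si](C)(C)C#C[C@@H](c1ccc(OC)cc1)[C@H](C(=O)OO)CC(=O)OCC | intermediate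
15 | (2R,3R)-2-(2-ethoxy-2-oxoethyl)-3-(4-methoxyphenyl)-5-(trimethylsilyl)pent-4-ynoic acid | C[Si](C)(C)C#C[C@@H](c1ccc(OC)cc1)[C@H](C(=O)O)CC(=O)OCC | intermediate
16 | 1-tert-butyl 4-ethyl (2R)-2-[(1R)-1-(4-methoxyphenyl)-3-(trimethylsilyl)prop-2-yn-1-yl]butanedioate | C[Si](C)(C)C#C[C@@H](c1ccc(OC)cc1)[C@H](C(=O)OC(C)(C)C)CC(=O)OCC | intermediate
17 | (3R,4S)-3-(tert-butoxycarbonyl)-4-(4-methoxyphenyl)hex-5-ynoic acid | C#C[C@@H](c1ccc(OC)cc1)[C@H](C(=O)OC(C)(C)C)CC(=O)O | intermediate
18 | dilithium salt of 17 (carboxylate and acetylide) | [Li+].[Li+].[C-]#C[C@@H](c1ccc(OC)cc1)[C@H](C(=O)OC(C)(C)C)CC(=O)[O-] | intermediate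
19 | dilithium ynolate carboxylate from 18 (oxide on the alkyne terminus) | [Li+].[Li+].[O-]C#C[C@@H](c1ccc(OC)cc1)[C@H](C(=O)OC(C)(C)C)CC(=O)[O-] | intermediate
20 | 1-tert-butyl 4-(triisopropylsilyl) (2R)-2-[(1R)-1-(4-methoxyphenyl)-3-(triisopropylsilyloxy)prop-2-yn-1-yl]butanedioate | CC(C)[Si](C(C)C)(C(C)C)OC#C[C@@H](c1ccc(OC)cc1)[C@H](C(=O)OC(C)(C)C)CC(=O)O[Si](C(C)C)(C(C)C)C(C)C | intermediate
21 | 3,4-dimethoxycyclobut-3-ene-1,2-dione (dimethyl squarate) | COC1=C(OC)C(=O)C1=O | starting material
22 | 4-hydroxy-2,3-dimethoxycyclobut-2-en-1-one (racemic) | COC1=C(OC)C(O)C1=O | intermediate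
23 | 4-(tert-butyldimethylsilyloxy)-2,3-dimethoxycyclobut-2-en-1-one (racemic) | COC1=C(OC)C(O[Si](C)(C)C(C)(C)C)C1=O | intermediate
24 | (3Z)-4-(tert-butyldimethylsilyloxy)-2,3-dimethoxybuta-1,3-dien-1-one | O=C=C(OC)/C(OC)=C/O[Si](C)(C)C(C)(C)C | intermediate
25 | 4-vinylcyclobutenone from 24 and 20 (2-side chain, 3-triisopropylsilyloxy, 4-methoxy, 4-[(Z)-2-(tert-butyldimethylsilyloxy)-1-methoxyethenyl]; mixture at the ring sp3 carbon) | O=C1C([C@@H](c2ccc(OC)cc2)[C@H](C(=O)OC(C)(C)C)CC(=O)O[Si](C(C)C)(C(C)C)C(C)C)=C(O[Si](C(C)C)(C(C)C)C(C)C)C1(OC)/C(OC)=C/O[Si](C)(C)C(C)(C)C | intermediate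
26 | dienylketene from ring opening of 25 | O=C=C([C@@H](c1ccc(OC)cc1)[C@H](C(=O)OC(C)(C)C)CC(=O)O[Si](C(C)C)(C(C)C)C(C)C)/C(O[Si](C(C)C)(C(C)C)C(C)C)=C(OC)\C(OC)=C\O[Si](C)(C)C(C)(C)C | intermediate
27 | cyclohexa-2,4-dienone tautomer of 28 (mixture at the ring sp3 carbon) | O=C1C([C@@H](c2ccc(OC)cc2)[C@H](C(=O)OC(C)(C)C)CC(=O)O[Si](C(C)C)(C(C)C)C(C)C)=C(O[Si](C(C)C)(C(C)C)C(C)C)C(OC)=C(OC)C1O[Si](C)(C)C(C)(C)C | intermediate
28 | 1-tert-butyl 4-(triisopropylsilyl) (2R)-2-[(R)-[3-(tert-butyldimethylsilyloxy)-2-hydroxy-4,5-dimethoxy-6-(triisopropylsilyloxy)phenyl](4-methoxyphenyl)methyl]butanedioate | Oc1c(O[Si](C)(C)C(C)(C)C)c(OC)c(OC)c(O[Si](C(C)C)(C(C)C)C(C)C)c1[C@@H](c1ccc(OC)cc1)[C@H](C(=O)OC(C)(C)C)CC(=O)O[Si](C(C)C)(C(C)C)C(C)C | intermediate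
29 | 1-tert-butyl 4-(triisopropylsilyl) (2R)-2-[(R)-[2,3-bis(tert-butyldimethylsilyloxy)-4,5-dimethoxy-6-(triisopropylsilyloxy)phenyl](4-methoxyphenyl)methyl]butanedioate | CC(C)(C)[Si](C)(C)Oc1c(O[Si](C)(C)C(C)(C)C)c(OC)c(OC)c(O[Si](C(C)C)(C(C)C)C(C)C)c1[C@@H](c1ccc(OC)cc1)[C@H](C(=O)OC(C)(C)C)CC(=O)O[Si](C(C)C)(C(C)C)C(C)C | intermediate
30 | (3R,4R)-4-[2,3-bis(tert-butyldimethylsilyloxy)-4,5-dimethoxy-6-(triisopropylsilyloxy)phenyl]-3-(tert-butoxycarbonyl)-4-(4-methoxyphenyl)butanoic acid | CC(C)(C)[Si](C)(C)Oc1c(O[Si](C)(C)C(C)(C)C)c(OC)c(OC)c(O[Si](C(C)C)(C(C)C)C(C)C)c1[C@@H](c1ccc(OC)cc1)[C@H](C(=O)OC(C)(C)C)CC(=O)O | intermediate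
31 | 2-hydroxy-4,6-dimethoxybenzaldehyde | COc1cc(O)c(C=O)c(OC)c1 | starting material
32 | 4-methoxyphenylmagnesium bromide | COc1ccc([Mg]Br)cc1 | starting material
33 | 2-[hydroxy(4-methoxyphenyl)methyl]-3,5-dimethoxyphenol (racemic) | COc1ccc(C(O)c2c(O)cc(OC)cc2OC)cc1 | intermediate
34 | 3,5-dimethoxy-2-[(4-methoxyphenyl)(4-methylbenzenesulfonyl)methyl]phenol (racemic) | COc1ccc(C(c2c(O)cc(OC)cc2OC)S(=O)(=O)c2ccc(C)cc2)cc1 | intermediate
35 | tert-butyl (2R,3R)-3-[2,3-bis(tert-butyldimethylsilyloxy)-4,5-dimethoxy-6-(triisopropylsilyloxy)phenyl]-2-[2-(1H-imidazol-1-yl)-2-oxoethyl]-3-(4-methoxyphenyl)propanoate | CC(C)(C)[Si](C)(C)Oc1c(O[Si](C)(C)C(C)(C)C)c(OC)c(OC)c(O[Si](C(C)C)(C(C)C)C(C)C)c1[C@@H](c1ccc(OC)cc1)[C@H](C(=O)OC(C)(C)C)CC(=O)n1ccnc1 | intermediate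
36 | 3,5-dimethoxy-6-[(4-methoxyphenyl)methylidene]cyclohexa-2,4-dien-1-one | O=C1C=C(OC)C=C(OC)C1=Cc1ccc(OC)cc1 | intermediate
37 | tert-butyl (2S,3R)-3-[2,3-bis(tert-butyldimethylsilyloxy)-4,5-dimethoxy-6-(triisopropylsilyloxy)phenyl]-2-[(3R,4S)-5,7-dimethoxy-4-(4-methoxyphenyl)-2-oxo-3,4-dihydro-2H-chromen-3-yl]-3-(4-methoxyphenyl)propanoate | CC(C)(C)[Si](C)(C)Oc1c(O[Si](C)(C)C(C)(C)C)c(OC)c(OC)c(O[Si](C(C)C)(C(C)C)C(C)C)c1[C@@H](c1ccc(OC)cc1)[C@H](C(=O)OC(C)(C)C)[C@@H]1C(=O)Oc2cc(OC)cc(OC)c2[C@@H]1c1ccc(OC)cc1 | intermediate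
38 | tert-butyl (2S,3R)-3-[2,3-bis(tert-butyldimethylsilyloxy)-4,5-dimethoxy-6-(triisopropylsilyloxy)phenyl]-2-[(3S,4S)-5,7-dimethoxy-4-(4-methoxyphenyl)-2-oxo-3,4-dihydro-2H-chromen-3-yl]-3-(4-methoxyphenyl)propanoate | CC(C)(C)[Si](C)(C)Oc1c(O[Si](C)(C)C(C)(C)C)c(OC)c(OC)c(O[Si](C(C)C)(C(C)C)C(C)C)c1[C@@H](c1ccc(OC)cc1)[C@H](C(=O)OC(C)(C)C)[C@H]1C(=O)Oc2cc(OC)cc(OC)c2[C@@H]1c1ccc(OC)cc1 | intermediate
39 | tert-butyl (2S,3R)-2-[(3S,4S)-5,7-dimethoxy-4-(4-methoxyphenyl)-2-oxo-3,4-dihydro-2H-chromen-3-yl]-3-(4-methoxyphenyl)-3-(2,3,6-trihydroxy-4,5-dimethoxyphenyl)propanoate | Oc1c(O)c(OC)c(OC)c(O)c1[C@@H](c1ccc(OC)cc1)[C@H](C(=O)OC(C)(C)C)[C@H]1C(=O)Oc2cc(OC)cc(OC)c2[C@@H]1c1ccc(OC)cc1 | intermediate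
40 | (2S,3R)-2-[(3S,4S)-5,7-dihydroxy-4-(4-hydroxyphenyl)-2-oxo-3,4-dihydro-2H-chromen-3-yl]-3-(4-hydroxyphenyl)-3-(pentahydroxyphenyl)propanoic acid | Oc1c(O)c(O)c(O)c(O)c1[C@@H](c1ccc(O)cc1)[C@H](C(=O)O)[C@H]1C(=O)Oc2cc(O)cc(O)c2[C@@H]1c1ccc(O)cc1 | intermediate
41 | (3S,4R)-3-[(3S,4S)-5,7-dihydroxy-4-(4-hydroxyphenyl)-2-oxo-3,4-dihydro-2H-chromen-3-yl]-5,6,7,8-tetrahydroxy-4-(4-hydroxyphenyl)-3,4-dihydro-2H-chromen-2-one | O=C1Oc2c(O)c(O)c(O)c(O)c2[C@@H](c2ccc(O)cc2)[C@H]1[C@H]1C(=O)Oc2cc(O)cc(O)c2[C@@H]1c1ccc(O)cc1 | target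

## Step count and least certain steps

Total: 19 steps. Longest linear sequence: 15 steps (steps 1 to 9, 12, 13, 16, 17, 18, 19).

**Step 12 (key step).** The most likely failure is a slow bimolecular [2+2]. The nucleophilic alkyne carbon of 20 carries the branched C4 substituent, so dimerisation or decomposition of the electron-rich vinylketene 24 may outrun the cycloaddition. Loss of the silyl ester would also let the free acid add to the ynol ether.

The fallback sets out from 20 and 21 and comes back at 39. It replaces the pericyclic cascade by the known maleoylcobalt route from cyclobutenediones and alkynes to benzoquinones.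
- CoCl(PPh3)3 inserts into the bond between the two carbonyl carbons of 21 to give the maleoylcobalt complex F1.
- After chloride abstraction (AgBF4, MeCN), F1 takes up alkyne 20 between its two acyl carbons and releases the quinone F2. The maleoyl unit is symmetric, so no regiochemical question arises.
- Na2S2O4 reduces F2 to the hydroquinone F3. It has the ring A oxygen pattern, with the triisopropylsilyl group on the oxygen of C8a instead of C5.
- TBSOTf and 2,6-lutidine give the tris-silyl ether F4, and aqueous acetic acid gives the acid F5.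
- The carbene annulation with 34 gives the cis lactone F6, and DBU gives the trans lactone F7.
- Buffered fluoride then converges on 39.

**Step 9.** The dianion 18 may be poorly soluble and its oxidation incomplete, silylation may occur partly on carbon, and hydrolysis of the silyl ester during isolation would destroy the ynol ether through addition of the liberated acid.

The fallback sets out from 17 and comes back at 19. It generates the ynolate by S–O cleavage of an alkynyl sulfonate instead of by acetylide oxidation.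
- [Hydroxy(tosyloxy)iodo]benzene converts the terminal alkyne of 17 into the alkynyl(phenyl)iodonium tosylate F8.
- With CuOTf (cat.) in MeCN, F8 rearranges to the alkynyl tosylate F9.
- Methyllithium (2 equiv, −78 °C, the first equivalent being consumed by the carboxylic acid) attacks sulfur and releases ynolate 19, which is silylated as in step 9.

**Step 16.** The acyl azolium from 35 is β-branched and very hindered, and 36 is a donor-stabilised, weakly electrophilic quinone methide. The result may be low conversion, or poor facial selectivity at C4′ if catalyst and the C3 centre are mismatched.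

The fallback sets out from 30 and 1 and comes back at 38. It closes ring B by an intramolecular Friedel–Crafts reaction instead of a cycloaddition.
- Acid 30 is esterified with 3,5-dimethoxyphenol (DCC, DMAP) to the aryl ester F10.
- The lithium enolate of F10 (LiHMDS, −78 °C, formed at the unhindered C3′) adds to aldehyde 1 to give the aldol carbinol F11 as an epimer mixture.
- A catalytic Lewis acid (Sc(OTf)3, CH2Cl2, 0 °C) ionises the 4-methoxybenzylic alcohol of either epimer, and the ester arene closes the lactone.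
- DBU then equilibrates C3′ to 38. The facial selectivity relative to C3 rests on substrate control in this variant.

**Step 2.** The enantioselectivity may be insufficient with the electron-rich anisylidene acceptor, and the sense of induction is assumed.

The fallback sets out from 3 and comes back at 10. It replaces catalyst control by a resolution on the auxiliary that is introduced anyway.
- (Trimethylsilyl)ethynylmagnesium bromide adds 1,4 to 3 (THF, −40 °C) to give the racemic adduct F12.
- Hydrolysis and decarboxylation as in step 3 give the racemic acid F13.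
- Coupling with 8 as in step 4 gives 10 together with its diastereomer F14, and 10 is separated by chromatography or crystallisation.

## Further compounds

F1 | step 12 | chlorobis(triphenylphosphine)(2,3-dimethoxymaleoyl)cobalt (1-cobaltacyclopent-3-ene-2,5-dione) | COC1=C(OC)C(=O)[Co](Cl)([P](c2ccccc2)(c2ccccc2)c2ccccc2)([P](c2ccccc2)(c2ccccc2)c2ccccc2)C1=O
F2 | step 12 | 1-tert-butyl 4-(triisopropylsilyl) (2R)-2-[(R)-[4,5-dimethoxy-3,6-dioxo-2-(triisopropylsilyloxy)cyclohexa-1,4-dien-1-yl](4-methoxyphenyl)methyl]butanedioate | O=C1C(OC)=C(OC)C(=O)C(O[Si](C(C)C)(C(C)C)C(C)C)=C1[C@@H](c1ccc(OC)cc1)[C@H](C(=O)OC(C)(C)C)CC(=O)O[Si](C(C)C)(C(C)C)C(C)C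
F3 | step 12 | 1-tert-butyl 4-(triisopropylsilyl) (2R)-2-[(R)-[2,5-dihydroxy-3,4-dimethoxy-6-(triisopropylsilyloxy)phenyl](4-methoxyphenyl)methyl]butanedioate | Oc1c(OC)c(OC)c(O)c(O[Si](C(C)C)(C(C)C)C(C)C)c1[C@@H](c1ccc(OC)cc1)[C@H](C(=O)OC(C)(C)C)CC(=O)O[Si](C(C)C)(C(C)C)C(C)C
F4 | step 12 | 1-tert-butyl 4-(triisopropylsilyl) (2R)-2-[(R)-[2,5-bis(tert-butyldimethylsilyloxy)-3,4-dimethoxy-6-(triisopropylsilyloxy)phenyl](4-methoxyphenyl)methyl]butanedioate | CC(C)(C)[Si](C)(C)Oc1c(OC)c(OC)c(O[Si](C)(C)C(C)(C)C)c(O[Si](C(C)C)(C(C)C)C(C)C)c1[C@@H](c1ccc(OC)cc1)[C@H](C(=O)OC(C)(C)C)CC(=O)O[Si](C(C)C)(C(C)C)C(C)C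
F5 | step 12 | (3R,4R)-4-[2,5-bis(tert-butyldimethylsilyloxy)-3,4-dimethoxy-6-(triisopropylsilyloxy)phenyl]-3-(tert-butoxycarbonyl)-4-(4-methoxyphenyl)butanoic acid | CC(C)(C)[Si](C)(C)Oc1c(OC)c(OC)c(O[Si](C)(C)C(C)(C)C)c(O[Si](C(C)C)(C(C)C)C(C)C)c1[C@@H](c1ccc(OC)cc1)[C@H](C(=O)OC(C)(C)C)CC(=O)O
F6 | step 12 | tert-butyl (2S,3R)-3-[2,5-bis(tert-butyldimethylsilyloxy)-3,4-dimethoxy-6-(triisopropylsilyloxy)phenyl]-2-[(3R,4S)-5,7-dimethoxy-4-(4-methoxyphenyl)-2-oxo-3,4-dihydro-2H-chromen-3-yl]-3-(4-methoxyphenyl)propanoate | CC(C)(C)[Si](C)(C)Oc1c(OC)c(OC)c(O[Si](C)(C)C(C)(C)C)c(O[Si](C(C)C)(C(C)C)C(C)C)c1[C@@H](c1ccc(OC)cc1)[C@H](C(=O)OC(C)(C)C)[C@@H]1C(=O)Oc2cc(OC)cc(OC)c2[C@@H]1c1ccc(OC)cc1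
F7 | step 12 | tert-butyl (2S,3R)-3-[2,5-bis(tert-butyldimethylsilyloxy)-3,4-dimethoxy-6-(triisopropylsilyloxy)phenyl]-2-[(3S,4S)-5,7-dimethoxy-4-(4-methoxyphenyl)-2-oxo-3,4-dihydro-2H-chromen-3-yl]-3-(4-methoxyphenyl)propanoate | CC(C)(C)[Si](C)(C)Oc1c(OC)c(OC)c(O[Si](C)(C)C(C)(C)C)c(O[Si](C(C)C)(C(C)C)C(C)C)c1[C@@H](c1ccc(OC)cc1)[C@H](C(=O)OC(C)(C)C)[C@H]1C(=O)Oc2cc(OC)cc(OC)c2[C@@H]1c1ccc(OC)cc1
F8 | step 9 | [(3R,4R)-4-(tert-butoxycarbonyl)-5-carboxy-3-(4-methoxyphenyl)pent-1-yn-1-yl](phenyl)iodonium 4-methylbenzenesulfonate | c1ccccc1[I+]C#C[C@@H](c1ccc(OC)cc1)[C@H](C(=O)OC(C)(C)C)CC(=O)O.Cc1ccc(S(=O)(=O)[O-])cc1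
F9 | step 9 | (3R,4R)-3-(tert-butoxycarbonyl)-4-(4-methoxyphenyl)-6-[(4-methylbenzenesulfonyl)oxy]hex-5-ynoic acid | Cc1ccc(S(=O)(=O)OC#C[C@@H](c2ccc(OC)cc2)[C@H](C(=O)OC(C)(C)C)CC(=O)O)cc1
F10 | step 16 | 1-tert-butyl 4-(3,5-dimethoxyphenyl) (2R)-2-[(R)-[2,3-bis(tert-butyldimethylsilyloxy)-4,5-dimethoxy-6-(triisopropylsilyloxy)phenyl](4-methoxyphenyl)methyl]butanedioate | CC(C)(C)[Si](C)(C)Oc1c(O[Si](C)(C)C(C)(C)C)c(OC)c(OC)c(O[Si](C(C)C)(C(C)C)C(C)C)c1[C@@H](c1ccc(OC)cc1)[C@H](C(=O)OC(C)(C)C)CC(=O)Oc1cc(OC)cc(OC)c1
F11 | step 16 | 1-tert-butyl 4-(3,5-dimethoxyphenyl) (2S)-2-[(R)-[2,3-bis(tert-butyldimethylsilyloxy)-4,5-dimethoxy-6-(triisopropylsilyloxy)phenyl](4-methoxyphenyl)methyl]-3-[hydroxy(4-methoxyphenyl)methyl]butanedioate (epimer mixture at C3 and at the carbinol carbon) | CC(C)(C)[Si](C)(C)Oc1c(O[Si](C)(C)C(C)(C)C)c(OC)c(OC)c(O[Si](C(C)C)(C(C)C)C(C)C)c1[C@@H](c1ccc(OC)cc1)[C@H](C(=O)OC(C)(C)C)C(C(=O)Oc1cc(OC)cc(OC)c1)C(O)c1ccc(OC)cc1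
F12 | step 2 | 5-[1-(4-methoxyphenyl)-3-(trimethylsilyl)prop-2-yn-1-yl]-2,2-dimethyl-1,3-dioxane-4,6-dione (racemic) | C[Si](C)(C)C#CC(c1ccc(OC)cc1)C1C(=O)OC(C)(C)OC1=O
F13 | step 2 | 3-(4-methoxyphenyl)-5-(trimethylsilyl)pent-4-ynoic acid (racemic) | C[Si](C)(C)C#CC(c1ccc(OC)cc1)CC(=O)O
F14 | step 2 | (4R)-4-benzyl-3-[(3S)-3-(4-methoxyphenyl)-5-(trimethylsilyl)pent-4-ynoyl]-1,3-oxazolidin-2-one | C[Si](C)(C)C#C[C@H](c1ccc(OC)cc1)CC(=O)N1[C@H](Cc2ccccc2)COC1=O
A1 | alternative 1 | (3S,4R)-3-[(3S,4S)-5,7-dimethoxy-4-(4-methoxyphenyl)-2-oxo-3,4-dihydro-2H-chromen-3-yl]-5,6,7,8-tetramethoxy-4-(4-methoxyphenyl)-3,4-dihydro-2H-chromen-2-one | O=C1Oc2c(OC)c(OC)c(OC)c(OC)c2[C@@H](c2ccc(OC)cc2)[C@H]1[C@H]1C(=O)Oc2cc(OC)cc(OC)c2[C@@H]1c1ccc(OC)cc1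
A2 | alternative 1 | 2-[(3R,4S)-5,7-dimethoxy-4-(4-methoxyphenyl)-2-oxo-3,4-dihydro-2H-chromen-3-yl]acetic acid | OC(=O)C[C@H]1C(=O)Oc2cc(OC)cc(OC)c2[C@@H]1c1ccc(OC)cc1
A3 | alternative 1 | 2,3,4,5-tetramethoxy-6-[(4-methoxyphenyl)methylidene]cyclohexa-2,4-dien-1-one | O=C1C(OC)=C(OC)C(OC)=C(OC)C1=Cc1ccc(OC)cc1
A4 | alternative 2 | (1E,3E)-1,4-bis(4-methoxyphenyl)buta-1,3-diene | COc1ccc(/C=C/C=C/c2ccc(OC)cc2)cc1
A5 | alternative 2 | methyl (2E)-4-oxo-4-(2-oxo-1,3-oxazolidin-3-yl)but-2-enoate | COC(=O)/C=C/C(=O)N1CCOC1=O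
A6 | alternative 2 | methyl 2,5-bis(4-methoxyphenyl)-6-(2-oxo-1,3-oxazolidine-3-carbonyl)cyclohex-3-ene-1-carboxylate (aryl groups cis, carbonyl groups trans, configuration as in the SMILES) | C1=C[C@H](c2ccc(OC)cc2)[C@H](C(=O)N2CCOC2=O)[C@@H](C(=O)OC)[C@@H]1c1ccc(OC)cc1
A7 | alternative 3 | 1-(3,5-dimethoxyphenyl) 4-methyl 2-[hydroxy(4-methoxyphenyl)methyl]-3-[(R)-(4-methoxyphenyl)(pentamethoxyphenyl)methyl]butanedioate (either carbinol epimer, other centres as in the SMILES) | COc1c(OC)c(OC)c(OC)c(OC)c1[C@@H](c1ccc(OC)cc1)[C@H](C(=O)OC)[C@@H](C(=O)Oc1cc(OC)cc(OC)c1)C(O)c1ccc(OC)cc1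
A8 | alternative 3 | methyl (2S,3R)-2-[(3S,4S)-5,7-dimethoxy-4-(4-methoxyphenyl)-2-oxo-3,4-dihydro-2H-chromen-3-yl]-3-(4-methoxyphenyl)-3-(pentamethoxyphenyl)propanoate | COc1c(OC)c(OC)c(OC)c(OC)c1[C@@H](c1ccc(OC)cc1)[C@H](C(=O)OC)[C@H]1C(=O)Oc2cc(OC)cc(OC)c2[C@@H]1c1ccc(OC)cc1
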